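Retrosynthesis (ring numbered C1(=O), C2(OH), C3(C15H31), C4(=O), C5(OMe), C6(H)): the quinone is taken back to a pentasubstituted benzene oxygenated at C1, C2, C4 and C5, and the ring is cut at C6–C5 and C1–C2.
These two cuts release the C1–C6 edge as ethoxyacetylene and leave C5–C4–C3–C2 as an oxygenated vinylketene, stored as a squarate-derived cyclobutenone.
Enabling feature: C6 is the only ring C–H and lies between two oxygen-bearing carbons (C1, C5), while C2–C5 carry O, C15H31, O, O; a ketene/ynol-ether union delivers exactly this pattern, with the CH carbon bound to the ketene carbon.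
Forward: diisopropyl squarate is mono-reduced, MOM-protected and given the C15 chain (1-bromopentadecane, via the iodide and the lithium reagent) with 1,3-carbonyl transposition; thermal benzannulation with ethoxyacetylene then builds the only ring.
O-Methylation, MOM removal, oxidative de-ethylation to the quinone and de-isopropylation complete the target.
Stereochemistry: the target has no stereocentre; the racemic sp3 centres of the four-membered intermediates vanish on aromatization.

Key step: step 5

Remark: the side chain is unbranched n-pentadecyl (fifteen carbons outside the ring), and the target is handled as its 2-hydroxy-1,4-benzoquinone tautomer.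

Step 1
Reactants: 1 diisopropyl squarate [3,4-di(propan-2-yloxy)cyclobut-3-ene-1,2-dione]
Product: 2 4-hydroxy-2,3-di(propan-2-yloxy)cyclobut-2-en-1-one (racemic)
Conditions: LiAlH(OtBu)3 (1.05 equiv), THF, −78 to −20 °C; cold H2O work-up; used crude
Reagents that add atoms: none
Why: Mono-reduction of a vinylogous diester by a bulky, mild hydride (1,2-reduction of one squarate carbonyl): the aluminium alkoxide formed resists further hydride and the enol ethers are untouched; the new carbinol centre is racemic and is erased at the aromatization stage.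

Step 2
Reactants: 2 4-hydroxy-2,3-di(propan-2-yloxy)cyclobut-2-en-1-one
Product: 3 4-(methoxymethoxy)-2,3-di(propan-2-yloxy)cyclobut-2-en-1-one (racemic)
Conditions: MOMCl (1.5 equiv), iPr2NEt (2 equiv), CH2Cl2, 0 °C to rt
Reagents that add atoms: chloromethyl methyl ether (MOMCl), COCCl
Why: O-Alkylation of the secondary alcohol with a reactive α-chloro ether under mild amine base (MOM acetal formation); an acetal is chosen because, unlike a silyl group, it cannot migrate to the neighbouring phenol oxygen during the later O-methylation, and it survives organolithium addition.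

Step 3
Reactants: 4 1-bromopentadecane
Product: 5 1-iodopentadecane
Conditions: NaI (1.5 equiv), acetone, reflux
Reagents that add atoms: sodium iodide, [Na+].[I-]
Why: Finkelstein halide exchange, an SN2 displacement of the primary bromide by iodide driven by precipitation of NaBr from acetone; the iodide is made because lithium–iodine exchange with tert-butyllithium is clean for primary alkyl iodides.

Step 4
Reactants: 3 4-(methoxymethoxy)-2,3-di(propan-2-yloxy)cyclobut-2-en-1-one; 5 1-iodopentadecane
Product: 8 4-(methoxymethoxy)-3-pentadecyl-2-(propan-2-yloxy)cyclobut-2-en-1-one (racemic), via pentadecyllithium 6 (not isolated), via lithium alkoxide adduct 7 (not isolated)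
Conditions: 5, tert-butyllithium (2.1 equiv), Et2O–pentane, −78 °C; add 3 in THF, −78 °C; then 1 M aq. HCl, THF, 0 °C
Reagents that add atoms: water, O
Why: Lithium–iodine exchange gives the primary alkyllithium, which adds 1,2 to the only carbonyl of 3; dilute acid then ionizes the tertiary allylic alcohol to a dialkoxy-stabilized cyclobutenyl cation that is hydrated at the remote isopropoxy carbon and loses propan-2-ol (1,3-carbonyl transposition of a vinylogous ester, the Stork–Danheiser sequence as applied to squarate adducts); the stereocentre created in 7 is uncontrolled and destroyed in the same flask.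

Step 5
Reactants: 8 4-(methoxymethoxy)-3-pentadecyl-2-(propan-2-yloxy)cyclobut-2-en-1-one; 9 ethoxyacetylene (ethoxyethyne)
Product: 14 5-ethoxy-2-(methoxymethoxy)-3-pentadecyl-4-(propan-2-yloxy)phenol, via vinylketene 10 (not isolated), via vinylcyclobutenone 11 (not isolated), via dienylketene 12 (not isolated), via cyclohexadienone 13 (not isolated)
Conditions: 9 (3 equiv, hexane solution), toluene, sealed tube, 80 °C then 110 °C
Reagents that add atoms: none
Why: Heating opens cyclobutenone 8 by 4π-electrocyclic cleavage of its C(=O)–CH(OMOM) bond to vinylketene 10, whose ketene C=C undergoes a regiospecific [2+2] cycloaddition with the electron-rich alkyne 9 to give 11; a second 4π opening gives dienylketene 12, 6π electrocyclization gives 13 and tautomerization gives the phenol, so the CH–C(OH) and C(OEt)–C(OiPr) ring bonds are made in one operation. The closest known reaction type is the Danheiser benzannulation of cyclobutenones with alkoxyacetylenes, whose second half is the ring expansion known for 4-alkenyl-4-alkoxycyclobutenones. The only ring closed is the benzene ring, by thermal disrotatory 6π electrocyclization of the dienylketene (a formal [4+2] union of a four-carbon vinylketene with a two-carbon alkyne). No stereocentre is created, since the sp3 carbons of 8, 11 and 13 become sp2 on aromatization. The step needs regiocontrol in the alkyne uptake and the right torquoselectivity: the nucleophilic CH terminus of the ynol ether attacks the electrophilic ketene carbon, which places CH next to the future phenol carbon and C–OEt next to C–OiPr, while the oxygen donors (OMOM in 8, OiPr in 11) rotate outward so that the alkenyl arm turns inward and can close onto the ketene.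

Step 6
Reactants: 14 5-ethoxy-2-(methoxymethoxy)-3-pentadecyl-4-(propan-2-yloxy)phenol
Product: 15 1-ethoxy-5-methoxy-4-(methoxymethoxy)-3-pentadecyl-2-(propan-2-yloxy)benzene
Conditions: MeI (3 equiv), K2CO3 (2 equiv), DMF, rt
Reagents that add atoms: iodomethane (MeI), CI
Why: Williamson etherification of the only free phenol; the flanking MOM acetal cannot migrate, so the methyl group is placed unambiguously on the oxygen that came from the ketene carbonyl.

Step 7
Reactants: 15 1-ethoxy-5-methoxy-4-(methoxymethoxy)-3-pentadecyl-2-(propan-2-yloxy)benzene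
Product: 16 4-ethoxy-6-methoxy-2-pentadecyl-3-(propan-2-yloxy)phenol
Conditions: conc. HCl (cat.), MeOH, 45 °C, argon
Reagents that add atoms: none
Why: Acid-catalysed transacetalization removes the MOM group as dimethoxymethane, while the aryl isopropyl, ethyl and methyl ethers are stable to methanolic HCl.

Step 8
Reactants: 16 4-ethoxy-6-methoxy-2-pentadecyl-3-(propan-2-yloxy)phenol
Product: 17 5-methoxy-3-pentadecyl-2-(propan-2-yloxy)cyclohexa-2,5-diene-1,4-dione
Conditions: (NH4)2Ce(NO3)6 (2.2 equiv), MeCN–H2O (3:1), 0 °C, 10 min
Reagents that add atoms: water, O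
Why: Oxidative dealkylation of a para-alkoxyphenol by tetravalent cerium: two-electron oxidation of the only free phenol gives a phenoxonium ion that water attacks at the para (ethoxy-bearing) carbon, and loss of ethanol from the hemiketal gives the 1,4-quinone, with the carbonyl pair fixed by the position of the free hydroxyl.

Step 9
Reactants: 17 5-methoxy-3-pentadecyl-2-(propan-2-yloxy)cyclohexa-2,5-diene-1,4-dione
Product: 18 2-hydroxy-5-methoxy-3-pentadecylcyclohexa-2,5-diene-1,4-dione (target)
Conditions: BCl3 (1.5 equiv, 1 M in CH2Cl2), CH2Cl2, −78 to −20 °C; then H2O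
Reagents that add atoms: none
Why: Lewis-acid dealkylation of a vinylogous ester: BCl3 chelates the isopropoxy oxygen and the adjacent quinone carbonyl, and the secondary C–O bond should be cleaved (ionization or chloride attack) much faster than the methyl C–O bond of the other vinylogous ester, as in the selective cleavage of aryl isopropyl ethers beside methyl ethers; hydrolysis of the boron chelate frees the hydroxyquinone.

Compound list
1 | diisopropyl squarate, 3,4-di(propan-2-yloxy)cyclobut-3-ene-1,2-dione | CC(C)OC1=C(OC(C)C)C(=O)C1=O | starting material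
2 | 4-hydroxy-2,3-di(propan-2-yloxy)cyclobut-2-en-1-one (racemic) | O=C1C(OC(C)C)=C(OC(C)C)C1O | intermediate
3 | 4-(methoxymethoxy)-2,3-di(propan-2-yloxy)cyclobut-2-en-1-one (racemic) | O=C1C(OC(C)C)=C(OC(C)C)C1OCOC | intermediate
4 | 1-bromopentadecane | CCCCCCCCCCCCCCCBr | starting material
5 | 1-iodopentadecane | CCCCCCCCCCCCCCCI | intermediate
6 | pentadecyllithium | [Li]CCCCCCCCCCCCCCC | intermediate (not isolated)
7 | lithium 4-(methoxymethoxy)-1-pentadecyl-2,3-di(propan-2-yloxy)cyclobut-2-en-1-olate (diastereomer mixture) | [Li+].[O-]C1(CCCCCCCCCCCCCCC)C(OC(C)C)=C(OC(C)C)C1OCOC | intermediate (not isolated)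
8 | 4-(methoxymethoxy)-3-pentadecyl-2-(propan-2-yloxy)cyclobut-2-en-1-one (racemic) | O=C1C(OC(C)C)=C(CCCCCCCCCCCCCCC)C1OCOC | intermediate
9 | ethoxyacetylene (ethoxyethyne) | C#COCC | starting material
10 | vinylketene, (3E)-4-(methoxymethoxy)-3-pentadecyl-2-(propan-2-yloxy)buta-1,3-dien-1-one | O=C=C(OC(C)C)/C(CCCCCCCCCCCCCCC)=C/OCOC | intermediate (not isolated)
11 | vinylcyclobutenone, 3-ethoxy-4-[(1E)-1-(methoxymethoxy)heptadec-1-en-2-yl]-4-(propan-2-yloxy)cyclobut-2-en-1-one (racemic) | O=C1C=C(OCC)C1(OC(C)C)/C(CCCCCCCCCCCCCCC)=C/OCOC | intermediate (not isolated)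
12 | dienylketene, (3Z,5E)-3-ethoxy-6-(methoxymethoxy)-5-pentadecyl-4-(propan-2-yloxy)hexa-1,3,5-trien-1-one | O=C=C/C(OCC)=C(OC(C)C)\C(CCCCCCCCCCCCCCC)=C\OCOC | intermediate (not isolated)
13 | cyclohexadienone, 3-ethoxy-6-(methoxymethoxy)-5-pentadecyl-4-(propan-2-yloxy)cyclohexa-2,4-dien-1-one (racemic) | O=C1C=C(OCC)C(OC(C)C)=C(CCCCCCCCCCCCCCC)C1OCOC | intermediate (not isolated)
14 | 5-ethoxy-2-(methoxymethoxy)-3-pentadecyl-4-(propan-2-yloxy)phenol | Oc1cc(OCC)c(OC(C)C)c(CCCCCCCCCCCCCCC)c1OCOC | intermediate
15 | 1-ethoxy-5-methoxy-4-(methoxymethoxy)-3-pentadecyl-2-(propan-2-yloxy)benzene | COc1cc(OCC)c(OC(C)C)c(CCCCCCCCCCCCCCC)c1OCOC | intermediate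
16 | 4-ethoxy-6-methoxy-2-pentadecyl-3-(propan-2-yloxy)phenol | COc1cc(OCC)c(OC(C)C)c(CCCCCCCCCCCCCCC)c1O | intermediate
17 | 5-methoxy-3-pentadecyl-2-(propan-2-yloxy)cyclohexa-2,5-diene-1,4-dione | CCCCCCCCCCCCCCCC1=C(OC(C)C)C(=O)C=C(OC)C1=O | intermediate
18 | 2-hydroxy-5-methoxy-3-pentadecylcyclohexa-2,5-diene-1,4-dione | CCCCCCCCCCCCCCCC1=C(O)C(=O)C=C(OC)C1=O | target

Total step count: 9. Longest linear sequence: 8 steps (1 to 18 through steps 1, 2, 4, 5, 6, 7, 8 and 9; step 3 is a one-step branch that prepares the iodide).

Steps most likely to fail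

Step 5. The strongly oxygenated vinylketene may dimerize, be captured by the product phenol as an aryl ester, or take up the alkyne too slowly, so that conversion to the arene stalls. The fallback sets out from 1 and returns at 17; it builds the ring stepwise by carbonyl addition of a two-carbon alkenyl unit and ring expansion of a 4-alkenyl-4-hydroxycyclobutenone. Pentadecyllithium 6 is added to 1 (THF, −78 °C; aq. NH4Cl) to give 4-hydroxy-4-pentadecyl-2,3-di(propan-2-yloxy)cyclobut-2-en-1-one F1. Conc. HCl (cat.) in CH2Cl2 should convert it, with loss of propan-2-ol, into 3-pentadecyl-4-(propan-2-yloxy)cyclobut-3-ene-1,2-dione F2. (Z)-2-Methoxyethenyllithium F3, made from (Z)-1-bromo-2-methoxyethene and tert-butyllithium at −78 °C, should add to the ketone-like carbonyl next to the isopropoxy-bearing carbon to give 4-hydroxy-4-[(Z)-2-methoxyethenyl]-2-pentadecyl-3-(propan-2-yloxy)cyclobut-2-en-1-one F4. Heating in toluene at 110 °C should give, by 4π ring opening, 6π closure and tautomerization, 5-methoxy-3-pentadecyl-2-(propan-2-yloxy)benzene-1,4-diol F5, which Ag2O in Et2O oxidizes to 17; the route continues with step 9.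

Step 9. The methyl group of the second vinylogous ester may be lost as well, or chloride may add to the Lewis-acid-activated quinone. The fallback sets out from 17 and returns at 18; it moves the dealkylation to the arene oxidation level. Reductive acetylation of 17 (Zn, Ac2O, NaOAc, rt) should give 4-(acetyloxy)-5-methoxy-3-pentadecyl-2-(propan-2-yloxy)phenyl acetate F6. BCl3 (CH2Cl2, −78 to 0 °C) then cleaves the aryl isopropyl ether, an established selective reaction beside aryl methyl ethers and acetates, to give 4-(acetyloxy)-2-hydroxy-5-methoxy-3-pentadecylphenyl acetate F7. K2CO3 in MeOH under air removes both acetates, and the resulting 5-methoxy-3-pentadecylbenzene-1,2,4-triol F8 is oxidized by air in the same flask to 18, isolated after acidification.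

Step 8. Water may attack ortho instead of para to the phenol oxygen (ortho-quinone formation with loss of methanol), or the electron-rich ring may be over-oxidized in the strongly acidic aqueous medium. The fallback sets out from 16 and returns at 17; it uses a non-aqueous two-electron oxidation to an isolable quinone monoketal. PhI(OAc)2 in MeOH at 0 °C should convert 16, by para-selective capture of methanol, into 4-ethoxy-4,6-dimethoxy-2-pentadecyl-3-(propan-2-yloxy)cyclohexa-2,5-dien-1-one F9 (racemic). Aqueous oxalic acid in THF then hydrolyses the mixed ketal to 17.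

Further compounds
F1 | step 5 | 4-hydroxy-4-pentadecyl-2,3-di(propan-2-yloxy)cyclobut-2-en-1-one (racemic) | O=C1C(OC(C)C)=C(OC(C)C)C1(O)CCCCCCCCCCCCCCC
F2 | step 5 | 3-pentadecyl-4-(propan-2-yloxy)cyclobut-3-ene-1,2-dione | O=C1C(=O)C(CCCCCCCCCCCCCCC)=C1OC(C)C
F3 | step 5 | (Z)-2-methoxyethenyllithium | [Li]/C=C\OC
F4 | step 5 | 4-hydroxy-4-[(Z)-2-methoxyethenyl]-2-pentadecyl-3-(propan-2-yloxy)cyclobut-2-en-1-one (racemic) | O=C1C(CCCCCCCCCCCCCCC)=C(OC(C)C)C1(O)/C=C\OC
F5 | step 5 | 5-methoxy-3-pentadecyl-2-(propan-2-yloxy)benzene-1,4-diol | COc1cc(O)c(OC(C)C)c(CCCCCCCCCCCCCCC)c1O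
F6 | step 9 | 4-(acetyloxy)-5-methoxy-3-pentadecyl-2-(propan-2-yloxy)phenyl acetate | CC(=O)Oc1cc(OC)c(OC(C)=O)c(CCCCCCCCCCCCCCC)c1OC(C)C
F7 | step 9 | 4-(acetyloxy)-2-hydroxy-5-methoxy-3-pentadecylphenyl acetate | CC(=O)Oc1cc(OC)c(OC(C)=O)c(CCCCCCCCCCCCCCC)c1O
F8 | step 9 | 5-methoxy-3-pentadecylbenzene-1,2,4-triol | COc1cc(O)c(O)c(CCCCCCCCCCCCCCC)c1O
F9 | step 8 | 4-ethoxy-4,6-dimethoxy-2-pentadecyl-3-(propan-2-yloxy)cyclohexa-2,5-dien-1-one (racemic) | O=C1C(CCCCCCCCCCCCCCC)=C(OC(C)C)C(OCC)(OC)C=C1OC
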